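**Assumption:** positions are named with germacrane numbering (C1–C10 ring carbons, C11–C13 lactone branch, C14 = methyl on C10, C15 = methyl on C4); 3,4-dibromofuran-2(5H)-one and (R)-2-methylglycidol are taken as bought.

## Retrosynthetic overview

1. Target 22 ⇒ remove the C13 acetate and the O8 glycidate; the C13 carbon comes from a C11–Br handle (Stille) ⇒ bromo diol 16.
2. Ten-membered carbocycle (formed last) ⇒ C5=C6 by intramolecular vinylogous aldol condensation of the butenolide γ-CH2 onto a C5 aldehyde ⇒ 12.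
3. Key disconnection C7–C8: C4 of 3,4-dibromofuran-2(5H)-one, innately an acceptor carbon, is turned into a donor (β-acylvinyl anion, Ni/Cr) and adds to the C8 aldehyde of dialdehyde 9; the butenolide ring is bought.
4. 9 ⇒ double ozonolysis of divinyl alcohol 7 ⇒ epoxide + vinyl cuprate ⇒ oxolane diol 4 ⇒ Sharpless epoxidation/5-exo cyclisation of 8-hydroxylinalool ⇒ (R)-linalool.
5. Ring order: oxolane (step 2) → butenolide attached (step 5) → ten-membered ring (step 6); the side-chain oxirane comes from (R)-2-methylglycidol.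

## Route

Step 1
Reactants: 1 (R)-(−)-linalool
Product: 2 (2E,6R)-2,6-dimethylocta-2,7-diene-1,6-diol
Conditions: SeO2 (0.3 equiv), t-BuOOH (2 equiv), CH2Cl2, rt
Reagents that add atoms: tert-butyl hydroperoxide CC(C)(C)OO (oxygen relayed by SeO2)
Why: SeO2 allylic oxidation (ene reaction then [2,3]-sigmatropic shift) hydroxylates only the E-methyl group of the trisubstituted alkene and leaves the tertiary carbinol centre (later C4) untouched.

Step 2
Reactants: 2 (2E,6R)-2,6-dimethylocta-2,7-diene-1,6-diol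
Product: 4 (2R)-2-[(2S,5R)-5-ethenyl-5-methyloxolan-2-yl]propane-1,2-diol, via epoxy alcohol 3 (not isolated)
Conditions: Ti(OiPr)4, D-(−)-diethyl tartrate, t-BuOOH, 4 Å MS, CH2Cl2, −20 °C; then CSA (cat.), rt
Reagents that add atoms: tert-butyl hydroperoxide CC(C)(C)OO
Why: Sharpless asymmetric epoxidation of the primary allylic alcohol with the D-tartrate gives the (2R,3R)-epoxide, and 5-exo opening by the tertiary hydroxyl at the secondary epoxide carbon with inversion sets C1 (S) while the retained C–O bond sets C10 (R).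

Step 3
Reactants: 4 (2R)-2-[(2S,5R)-5-ethenyl-5-methyloxolan-2-yl]propane-1,2-diol
Product: 7 (2R)-2-[(2S,5R)-5-ethenyl-5-methyloxolan-2-yl]pent-4-en-2-ol, via primary tosylate 5 (not isolated), via epoxide 6 (not isolated)
Conditions: NaH (2.2 equiv), TsCl (1.0 equiv), THF, 0 °C→rt; then CuI (20 mol%), CH2=CHMgBr (3 equiv), −30→0 °C
Reagents that add atoms: vinylmagnesium bromide C=C[Mg]Br
Why: Selective sulfonylation of the primary alkoxide and Williamson closure give the terminal epoxide without touching C10, and copper-catalysed Grignard opening (SN2 at the CH2 terminus) brings in C8 as a vinyl group.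

Step 4
Reactants: 7 (2R)-2-[(2S,5R)-5-ethenyl-5-methyloxolan-2-yl]pent-4-en-2-ol
Product: 9 (2R,5S)-5-[(2R)-2-hydroxy-4-oxobutan-2-yl]-2-methyloxolane-2-carbaldehyde, via bis-ozonide 8 (not isolated)
Conditions: O3, CH2Cl2, −78 °C; then Me2S, −78 °C→rt
Reagents that add atoms: ozone [O-][O+]=O
Why: Ozonolysis with reductive work-up cleaves both terminal alkenes at once to the C5 and C8 aldehydes and no stereocentre is involved; the C5 aldehyde is expected to rest largely as the six-membered lactol with the C10 hydroxyl.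

Step 5
Reactants: 9 (2R,5S)-5-[(2R)-2-hydroxy-4-oxobutan-2-yl]-2-methyloxolane-2-carbaldehyde; 10 3,4-dibromofuran-2(5H)-one
Product: 12 (2R,5S)-5-[(2R,4S)-4-(4-bromo-5-oxo-2,5-dihydrofuran-3-yl)-2,4-dihydroxybutan-2-yl]-2-methyloxolane-2-carbaldehyde, via alkenylchromium dichloride 11 (not isolated)
Conditions: CrCl2 (4 equiv), NiCl2 (5 mol%), Kishi sulfonamide–oxazoline ligand (antipode matched to 8S, 4.4 equiv), Et3N, THF, rt; 10 (1.3 equiv)
Reagents that add atoms: none
Why: Nozaki–Hiyama–Kishi reaction, in which zerovalent nickel inserts into the more electron-poor C4–Br bond and transmetalation to chromium turns the normally electrophilic β-carbon of the butenolide into a β-acylvinyl anion (homoenolate-type donor) that adds to the unhindered C8 aldehyde (the C5 carbonyl is neopentyl and lactol-masked), with C8 (S) set by the chromium-bound chiral sulfonamide and supported by chelation through O10 with the C10 methyl axial (1,3-syn).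

Step 6
Reactants: 12 (2R,5S)-5-[(2R,4S)-4-(4-bromo-5-oxo-2,5-dihydrofuran-3-yl)-2,4-dihydroxybutan-2-yl]-2-methyloxolane-2-carbaldehyde
Product: 16 (1S,4R,5E,8S,10R)-11-bromo-1,4-epoxy-8,10-dihydroxy-13-norgermacra-5,7(11)-dien-12,6-olide, via silyloxyfuran 13 (not isolated), via silyl aldol adduct 14 (not isolated), via bis-silyl ether 15 (not isolated)
Conditions: TMSOTf (5 equiv), i-Pr2NEt (8 equiv), CH2Cl2 (1 mM, slow addition of 12), −78→0 °C; DBU (5 equiv), rt; then 1 M HCl, THF, 0 °C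
Reagents that add atoms: none
Why: Intramolecular vinylogous Mukaiyama aldol reaction of the in-situ 2-silyloxyfuran (γ-carbon C6) onto the C5 aldehyde followed by E1cB loss of silanolate closes the ten-membered ring, the cis-bridged oxolane allows only the 5E alkylidene geometry, and C11–Br (instead of CH2OAc) leaves no β-leaving group on the enolate.

Step 7
Reactants: 17 (R)-2-methylglycidol
Product: 18 (S)-2-methyloxirane-2-carboxylic acid
Conditions: RuCl3 (2 mol%), NaIO4 (3 equiv), MeCN/EtOAc/H2O, 0 °C→rt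
Reagents that add atoms: NaIO4 [Na+].[O-]I(=O)(=O)=O (oxygen relayed by RuO4)
Why: RuO4 oxidation (Sharpless RuCl3/NaIO4 protocol) takes the primary alcohol to the acid without touching the quaternary epoxide carbon, whose descriptor changes from R to S only through the priority switch.

Step 8
Reactants: 16 (1S,4R,5E,8S,10R)-11-bromo-1,4-epoxy-8,10-dihydroxy-13-norgermacra-5,7(11)-dien-12,6-olide; 18 (S)-2-methyloxirane-2-carboxylic acid
Product: 20 (1S,4R,5E,8S,10R)-11-bromo-1,4-epoxy-10-hydroxy-8-[(2S)-2-methyloxirane-2-carbonyloxy]-13-norgermacra-5,7(11)-dien-12,6-olide, via mixed anhydride 19 (not isolated)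
Conditions: 18, 2,4,6-trichlorobenzoyl chloride, Et3N, THF, rt; then 16, DMAP, toluene, rt
Reagents that add atoms: none
Why: Yamaguchi esterification acylates the secondary allylic C8 hydroxyl with retention while the tertiary C10 hydroxyl stays free, and O8 cannot translactonise because it is trans to C12 across C7=C11.

Step 9
Reactants: 20 (1S,4R,5E,8S,10R)-11-bromo-1,4-epoxy-10-hydroxy-8-[(2S)-2-methyloxirane-2-carbonyloxy]-13-norgermacra-5,7(11)-dien-12,6-olide
Product: 22 (1S,4R,5E,8S,10R)-13-acetoxy-1,4-epoxy-10-hydroxy-8-[(2S)-2-methyloxirane-2-carbonyloxy]germacra-5,7(11)-dien-12,6-olide (CNP0142137.1), via primary alcohol 21 (not isolated)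
Conditions: Bu3SnCH2OH (1.5 equiv), Pd(PPh3)4 (10 mol%), dioxane, 80 °C; then Ac2O, pyridine, 0 °C→rt
Reagents that add atoms: (tributylstannyl)methanol OC[Sn](CCCC)(CCCC)CCCC; acetic anhydride CC(=O)OC(C)=O
Why: Stille cross-coupling (hydroxymethyl transfer from tin) replaces the C11 bromide by CH2OH with the alkene geometry fixed by the ring, and pyridine-mediated acetylation esterifies only the new primary alcohol, not the tertiary C10 hydroxyl.

## Compound list

1 | (R)-(−)-linalool, (3R)-3,7-dimethylocta-1,6-dien-3-ol | CC(C)=CCC[C@@](C)(O)C=C | starting material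
2 | (2E,6R)-2,6-dimethylocta-2,7-diene-1,6-diol | OC/C(C)=C/CC[C@@](C)(O)C=C | intermediate
3 | [(2R,3R)-3-[(3R)-3-hydroxy-3-methylpent-4-en-1-yl]-2-methyloxiran-2-yl]methanol | OC[C@@]1(C)O[C@@H]1CC[C@@](C)(O)C=C | intermediate (not isolated)
4 | (2R)-2-[(2S,5R)-5-ethenyl-5-methyloxolan-2-yl]propane-1,2-diol | C=C[C@@]1(C)CC[C@H](O1)[C@](C)(O)CO | intermediate
5 | (2R)-2-[(2S,5R)-5-ethenyl-5-methyloxolan-2-yl]-2-hydroxypropyl 4-methylbenzenesulfonate | C=C[C@@]1(C)CC[C@H](O1)[C@](C)(O)COS(=O)(=O)c1ccc(C)cc1 | intermediate (not isolated)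
6 | (2R,5S)-2-ethenyl-2-methyl-5-[(2R)-2-methyloxiran-2-yl]oxolane | C=C[C@@]1(C)CC[C@H](O1)[C@@]2(C)CO2 | intermediate (not isolated)
7 | (2R)-2-[(2S,5R)-5-ethenyl-5-methyloxolan-2-yl]pent-4-en-2-ol | C=C[C@@]1(C)CC[C@H](O1)[C@](C)(O)CC=C | intermediate
8 | (2R)-2-[(2S,5R)-5-methyl-5-(1,2,4-trioxolan-3-yl)oxolan-2-yl]-1-(1,2,4-trioxolan-3-yl)propan-2-ol (bis-ozonide, trioxolane centres unassigned) | O1COOC1[C@@]2(C)CC[C@H](O2)[C@](C)(O)CC3OCOO3 | intermediate (not isolated)
9 | (2R,5S)-5-[(2R)-2-hydroxy-4-oxobutan-2-yl]-2-methyloxolane-2-carbaldehyde (open form of the lactol) | O=C[C@@]1(C)CC[C@H](O1)[C@](C)(O)CC=O | intermediate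
10 | 3,4-dibromofuran-2(5H)-one | BrC1=C(Br)C(=O)OC1 | starting material
11 | (4-bromo-5-oxo-2,5-dihydrofuran-3-yl)chromium dichloride | Cl[Cr](Cl)C1=C(Br)C(=O)OC1 | intermediate (not isolated)
12 | (2R,5S)-5-[(2R,4S)-4-(4-bromo-5-oxo-2,5-dihydrofuran-3-yl)-2,4-dihydroxybutan-2-yl]-2-methyloxolane-2-carbaldehyde | O=C[C@@]1(C)CC[C@H](O1)[C@](C)(O)C[C@H](O)C2=C(Br)C(=O)OC2 | intermediate
13 | (2R,5S)-5-[(2R,4S)-4-[4-bromo-5-(trimethylsilyloxy)furan-3-yl]-2,4-bis(trimethylsilyloxy)butan-2-yl]-2-methyloxolane-2-carbaldehyde | O=C[C@@]1(C)CC[C@H](O1)[C@](C)(O[Si](C)(C)C)C[C@H](O[Si](C)(C)C)c2coc(O[Si](C)(C)C)c2Br | intermediate (not isolated)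
14 | (1S,4R,8S,10R)-11-bromo-1,4-epoxy-5,8,10-tris(trimethylsilyloxy)-13-norgermacr-7(11)-en-12,6-olide (C5/C6 epimer mixture) | BrC1=C2C(C(O[Si](C)(C)C)[C@@]3(C)CC[C@H](O3)[C@](C)(O[Si](C)(C)C)C[C@@H]2O[Si](C)(C)C)OC1=O | intermediate (not isolated)
15 | (1S,4R,5E,8S,10R)-11-bromo-1,4-epoxy-8,10-bis(trimethylsilyloxy)-13-norgermacra-5,7(11)-dien-12,6-olide | BrC1=C2/C(=C\[C@@]3(C)CC[C@H](O3)[C@](C)(O[Si](C)(C)C)C[C@@H]2O[Si](C)(C)C)OC1=O | intermediate (not isolated)
16 | (1S,4R,5E,8S,10R)-11-bromo-1,4-epoxy-8,10-dihydroxy-13-norgermacra-5,7(11)-dien-12,6-olide | BrC1=C2/C(=C\[C@@]3(C)CC[C@H](O3)[C@](C)(O)C[C@@H]2O)OC1=O | intermediate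
17 | (R)-2-methylglycidol, [(2R)-2-methyloxiran-2-yl]methanol | OC[C@]1(C)CO1 | starting material
18 | (S)-2-methyloxirane-2-carboxylic acid | OC(=O)[C@]1(C)CO1 | intermediate
19 | (2S)-2-methyloxirane-2-carboxylic 2,4,6-trichlorobenzoic anhydride | O=C(OC(=O)c1c(Cl)cc(Cl)cc1Cl)[C@]1(C)CO1 | intermediate (not isolated)
20 | (1S,4R,5E,8S,10R)-11-bromo-1,4-epoxy-10-hydroxy-8-[(2S)-2-methyloxirane-2-carbonyloxy]-13-norgermacra-5,7(11)-dien-12,6-olide | BrC1=C2/C(=C\[C@@]3(C)CC[C@H](O3)[C@](C)(O)C[C@@H]2OC(=O)[C@]2(C)CO2)OC1=O | intermediate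
21 | (1S,4R,5E,8S,10R)-1,4-epoxy-10,13-dihydroxy-8-[(2S)-2-methyloxirane-2-carbonyloxy]germacra-5,7(11)-dien-12,6-olide | OCC1=C2/C(=C\[C@@]3(C)CC[C@H](O3)[C@](C)(O)C[C@@H]2OC(=O)[C@]2(C)CO2)OC1=O | intermediate (not isolated)
22 | (1S,4R,5E,8S,10R)-13-acetoxy-1,4-epoxy-10-hydroxy-8-[(2S)-2-methyloxirane-2-carbonyloxy]germacra-5,7(11)-dien-12,6-olide (CNP0142137.1) | CC(=O)OCC1=C2/C(=C\[C@@]3(C)CC[C@H](O3)[C@](C)(O)C[C@@H]2OC(=O)[C@]2(C)CO2)OC1=O | target

## Step count and risks

Total steps: 9. Longest linear sequence: 8 (steps 1–6, 8, 9; step 7 makes the side-chain acid).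

**Most likely to fail, in order:**

**Step 6 (ring closure).** Closing a ten-membered ring by a vinylogous aldol reaction is untested; oligomerisation or a stalled aldol adduct are the likely failure modes. Fallback, setting out from 9 and coming back at 16: the C5=C6 bond is made by an intramolecular Horner–Wadsworth–Emmons olefination instead. Mucobromic acid and diethyl phosphite give diethyl (3,4-dibromo-5-oxo-2,5-dihydrofuran-2-yl)phosphonate F3, which replaces 10 under the step 5 conditions. Through (4-bromo-2-diethoxyphosphoryl-5-oxo-2,5-dihydrofuran-3-yl)chromium dichloride F4 it adds to the C8 aldehyde of 9 and gives diethyl [4-bromo-3-[(1S,3R)-3-[(2S,5R)-5-formyl-5-methyloxolan-2-yl]-1,3-dihydroxybutyl]-5-oxo-2,5-dihydrofuran-2-yl]phosphonate F5. LiCl and i-Pr2NEt in MeCN at 1 mM (Masamune–Roush conditions) then close the ring directly to 16.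

**Step 5 (Ni/Cr coupling).** The coupling must choose the C8 over the C5 aldehyde and the C4–Br over the C3–Br bond. The facial sense of the chiral chromium complex for this new donor has to be established on the first run (Mosher analysis). Fallback, setting out from 16 as obtained with the wrong or mixed C8 configuration and coming back at 16 as the pure 8S alcohol: the stereocentre is reset on the macrocycle by reagent-controlled ketone reduction. The material is carried through step 6, so 16 is accompanied by (1S,4R,5E,8R,10R)-11-bromo-1,4-epoxy-8,10-dihydroxy-13-norgermacra-5,7(11)-dien-12,6-olide F1. Dess–Martin periodinane oxidises both epimers to the single ketone (1S,4R,5E,10R)-11-bromo-1,4-epoxy-10-hydroxy-8-oxo-13-norgermacra-5,7(11)-dien-12,6-olide F2. Corey–Bakshi–Shibata reduction ((R)-Me-CBS oxazaborolidine, catecholborane, −78 °C; alkenyl as the large group) returns 16.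

**Step 9 (Stille hydroxymethylation).** Transmetalation of an alkyl group to a hindered, tetrasubstituted α-bromo lactone may be too slow at temperatures the epoxy ester tolerates. Fallback, setting out from 20 and coming back at 21: the polarity at C11 is reversed. 20 is treated with CrCl2, NiCl2 (cat.) and paraformaldehyde in DMF at rt, so that the C11 alkenylchromium dichloride of 20 F6 adds to formaldehyde and gives 21, which is acetylated as in step 9 to 22.

## Further compounds

F1 | step 5 | (1S,4R,5E,8R,10R)-11-bromo-1,4-epoxy-8,10-dihydroxy-13-norgermacra-5,7(11)-dien-12,6-olide (8R epimer of 16) | BrC1=C2/C(=C\[C@@]3(C)CC[C@H](O3)[C@](C)(O)C[C@H]2O)OC1=O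
F2 | step 5 | (1S,4R,5E,10R)-11-bromo-1,4-epoxy-10-hydroxy-8-oxo-13-norgermacra-5,7(11)-dien-12,6-olide | BrC1=C2/C(=C\[C@@]3(C)CC[C@H](O3)[C@](C)(O)CC2=O)OC1=O
F3 | step 6 | diethyl (3,4-dibromo-5-oxo-2,5-dihydrofuran-2-yl)phosphonate | CCOP(=O)(OCC)C1OC(=O)C(Br)=C1Br
F4 | step 6 | (4-bromo-2-diethoxyphosphoryl-5-oxo-2,5-dihydrofuran-3-yl)chromium dichloride | CCOP(=O)(OCC)C1OC(=O)C(Br)=C1[Cr](Cl)Cl
F5 | step 6 | diethyl [4-bromo-3-[(1S,3R)-3-[(2S,5R)-5-formyl-5-methyloxolan-2-yl]-1,3-dihydroxybutyl]-5-oxo-2,5-dihydrofuran-2-yl]phosphonate | O=C[C@@]1(C)CC[C@H](O1)[C@](C)(O)C[C@H](O)C2=C(Br)C(=O)OC2P(=O)(OCC)OCC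
F6 | step 9 | C11 alkenylchromium dichloride of 20 (CrCl2 in place of Br) | Cl[Cr](Cl)C1=C2/C(=C\[C@@]3(C)CC[C@H](O3)[C@](C)(O)C[C@@H]2OC(=O)[C@]2(C)CO2)OC1=O
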